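## Retrosynthetic overview
- The last step cuts the side chain at C1'–C2'. This gives (R)-3-(iodomethyl)-5,7-dimethoxyphthalide and (S)-tridec-12-en-2-ol, joined by a light-driven Ni–H anti-Markovnikov hydroalkylation.
- The iodide comes from the 3-(hydroxymethyl)phthalide. Its γ-lactone (second ring formed) closes from an aryl glycol ester.
- The benzene ring (first ring formed) is built de novo by Alder–Rickert cycloaddition and ethylene extrusion of a dimethoxycyclohexadiene on a glycerate-derived ynoate. C3 is therefore the bought stereocentre of methyl (S)-glycerate acetonide.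
- The alkenol comes from (S)-propylene oxide (C13') and dec-9-enyl Grignard.
- Ring order: dioxolane (bought, temporary), then benzene, then γ-lactone.

Assumption: CIP analysis of the SMILES gives (3S,13'S), and compounds 1, 6, 13 and 14 are taken as catalogue chemicals.

## Route

**Step 1**
Reactants: 1 methyl (S)-2,2-dimethyl-1,3-dioxolane-4-carboxylate
Product: 3 (R)-4-ethynyl-2,2-dimethyl-1,3-dioxolane, via (S)-glyceraldehyde acetonide 2 (not isolated)
Conditions: DIBAL-H (1.05 equiv), CH2Cl2, −78 °C; MeOH; then K2CO3, Ohira–Bestmann reagent, MeOH, 0 °C → rt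
Reagents that add atoms: dimethyl (1-diazo-2-oxopropyl)phosphonate, COP(=O)(OC)C(=[N+]=[N-])C(C)=O
Why: Cold DIBAL-H stops at the aluminium hemiacetal, methanolysis frees aldehyde 2, and the in-flask Ohira–Bestmann (Seyferth–Gilbert) homologation under mild K2CO3/MeOH does not epimerise it, so the bought C–O stereocentre (future C3) is carried over and only its CIP label changes from S to R.

**Step 2**
Reactants: 3 (R)-4-ethynyl-2,2-dimethyl-1,3-dioxolane
Product: 5 methyl 3-[(4R)-2,2-dimethyl-1,3-dioxolan-4-yl]prop-2-ynoate, via lithium acetylide 4 (not isolated)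
Conditions: n-BuLi, THF, −78 °C; ClCO2Me, −78 → 0 °C
Reagents that add atoms: methyl chloroformate, COC(=O)Cl
Why: Acetylide C-acylation with a chloroformate, in which the stereocentre is not a reacting centre and the cold, base-free work-up avoids ynoate–allenoate isomerisation.

**Step 3**
Reactants: 5 methyl 3-[(4R)-2,2-dimethyl-1,3-dioxolan-4-yl]prop-2-ynoate; 6 1,5-dimethoxycyclohexa-1,4-diene
Product: 11 (R)-3-(hydroxymethyl)-5,7-dimethoxyisobenzofuran-1(3H)-one, via conjugated diene 7 (not isolated), via bicyclooctadiene adduct 8 (not isolated), via aryl dioxolane ester 9 (not isolated), via diol ester 10 (not isolated)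
Conditions: 6 (2.5 equiv), dichloromaleic anhydride (1 mol %), neat, sealed tube, 120 → 190 °C; cool; 2 M HCl/THF, 50 °C
Reagents that add atoms: none
Why: Alder–Rickert reaction in which 6 conjugates to 7, the donor-activated C4 terminus of 7 bonds to the β-carbon of ynoate 5 (placing the ester between OMe and the dioxolanyl group), adduct 8 loses ethylene by retro-Diels–Alder to give arene 9, and aqueous acid then removes the acetonide so the benzylic OH of 10 closes the favoured five-membered lactone, all with C3 never reacting and so keeping its configuration.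

**Step 4**
Reactants: 11 (R)-3-(hydroxymethyl)-5,7-dimethoxyisobenzofuran-1(3H)-one
Product: 12 (R)-3-(iodomethyl)-5,7-dimethoxyisobenzofuran-1(3H)-one
Conditions: I2, PPh3, imidazole, CH2Cl2, 0 °C → rt
Reagents that add atoms: iodine, II
Why: Appel (Garegg–Samuelsson) iodination by SN2 at the primary carbon only, under conditions that leave the lactone, the aryl ethers and C3 unchanged.

**Step 5**
Reactants: 13 10-bromodec-1-ene; 14 (S)-propylene oxide
Product: 16 (S)-tridec-12-en-2-ol, via dec-9-enylmagnesium bromide 15 (not isolated)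
Conditions: Mg, THF; CuI (10 mol %), 14, −30 → 0 °C; aqueous quench
Reagents that add atoms: none
Why: Copper-catalysed Grignard opening of a terminal epoxide by SN2 at the CH2 terminus, so the bought carbinol centre (C13') is untouched and stays S.

**Step 6**
Reactants: 12 (R)-3-(iodomethyl)-5,7-dimethoxyisobenzofuran-1(3H)-one; 16 (S)-tridec-12-en-2-ol (1.5 equiv)
Product: 17 (S)-3-[(S)-13-hydroxytetradecyl]-5,7-dimethoxyisobenzofuran-1(3H)-one
Conditions: 4CzIPN (2 mol %), NiBr2·glyme (10 mol %), dtbbpy (12 mol %), Hantzsch ester (1.5 equiv), Na2CO3 (1.5 equiv), DMA, 450 nm LEDs, 25 °C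
Reagents that add atoms: none
Why: Proposed new method: a silane-free, light-driven Ni–H anti-Markovnikov hydroalkylation in which 4CzIPN, reductively quenched by Hantzsch ester, takes (dtbbpy)Ni(II) to Ni(0/I), the Hantzsch pyridinium protonates it to Ni–H, insertion of the terminal alkene of 16 gives the linear alkyl–Ni, Ni(I) abstracts iodine from 12, and the primary radical is captured so that C(sp3)–C(sp3) reductive elimination from Ni(III) forms C1'–C2' with neither C3 nor C13' ever bearing a radical or metal; the closest known reaction type is the thermal, hydrosilane-driven NiH reductive hydroalkylation of α-olefins with alkyl iodides, and the new elements are the photochemical H+/e− supply and the iodolactone-type β-acyloxy iodide paired with an unprotected alkenol.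

## Compound list
1 | methyl (S)-2,2-dimethyl-1,3-dioxolane-4-carboxylate | COC(=O)[C@H]1OC(C)(C)OC1 | starting material
2 | (S)-2,2-dimethyl-1,3-dioxolane-4-carbaldehyde | O=C[C@H]1OC(C)(C)OC1 | intermediate (not isolated)
3 | (R)-4-ethynyl-2,2-dimethyl-1,3-dioxolane | C#C[C@H]1OC(C)(C)OC1 | intermediate
4 | [(4R)-2,2-dimethyl-1,3-dioxolan-4-yl]ethynyllithium | [Li]C#C[C@H]1OC(C)(C)OC1 | intermediate (not isolated)
5 | methyl 3-[(4R)-2,2-dimethyl-1,3-dioxolan-4-yl]prop-2-ynoate | COC(=O)C#C[C@H]1OC(C)(C)OC1 | intermediate
6 | 1,5-dimethoxycyclohexa-1,4-diene | COC1=CCC=C(OC)C1 | starting material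
7 | 1,3-dimethoxycyclohexa-1,3-diene | COC1=CC(OC)=CCC1 | intermediate (not isolated)
8 | methyl 3-[(4R)-2,2-dimethyl-1,3-dioxolan-4-yl]-1,5-dimethoxybicyclo[2.2.2]octa-2,5-diene-2-carboxylate (bridgehead epimers) | COC(=O)C1=C([C@H]2OC(C)(C)OC2)C2CCC1(OC)C=C2OC | intermediate (not isolated)
9 | methyl 2-[(4R)-2,2-dimethyl-1,3-dioxolan-4-yl]-4,6-dimethoxybenzoate | COC(=O)c1c(OC)cc(OC)cc1[C@H]1OC(C)(C)OC1 | intermediate (not isolated)
10 | methyl 2-[(1R)-1,2-dihydroxyethyl]-4,6-dimethoxybenzoate | COC(=O)c1c(OC)cc(OC)cc1[C@H](CO)O | intermediate (not isolated)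
11 | (R)-3-(hydroxymethyl)-5,7-dimethoxyisobenzofuran-1(3H)-one | COc1cc(OC)c2c(c1)[C@H](CO)OC2=O | intermediate
12 | (R)-3-(iodomethyl)-5,7-dimethoxyisobenzofuran-1(3H)-one | COc1cc(OC)c2c(c1)[C@H](CI)OC2=O | intermediate
13 | 10-bromodec-1-ene | C=CCCCCCCCCBr | starting material
14 | (S)-propylene oxide | C[C@H]1CO1 | starting material
15 | dec-9-en-1-ylmagnesium bromide | C=CCCCCCCCC[Mg]Br | intermediate (not isolated)
16 | (S)-tridec-12-en-2-ol | C=CCCCCCCCCC[C@H](C)O | intermediate
17 | (S)-3-[(S)-13-hydroxytetradecyl]-5,7-dimethoxyisobenzofuran-1(3H)-one | COc1cc(OC)c2c(c1)[C@H](CCCCCCCCCCCC[C@H](C)O)OC2=O | target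

## Step count and risks
Total steps: 6. Longest linear sequence: 5 (1 → 3 → 5 → 11 → 12 → 17). Step 5 is a one-step side branch.

**Step 6 (the new step).**
- The main risks are hydrodeiodination of 12 by Hantzsch ester and β-acyloxy elimination from the alkyl–Ni species.
- Further risks are a 1,2-acyloxy shift of the primary radical to the benzylic position and Ni–H chain walking that gives branched isomers.
- The fallback uses known chemistry, sets out from 12 and comes back at 17.
- Keck radical allylation of 12 with allyltributylstannane (AIBN, benzene, 80 °C) gives (S)-3-(but-3-en-1-yl)-5,7-dimethoxyisobenzofuran-1(3H)-one F1.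
- Separately, 9-bromonon-1-ene is converted with Mg into non-8-en-1-ylmagnesium bromide F2. F2 opens 14 (CuI cat.) to give (S)-dodec-11-en-2-ol F3.
- Cross metathesis of F1 with excess F3 (Grubbs II, CH2Cl2, 40 °C) gives (S)-3-[(3E,13S)-13-hydroxytetradec-3-en-1-yl]-5,7-dimethoxyisobenzofuran-1(3H)-one F4.
- Hydrogenation of the remote alkene of F4 (H2, 1 atm, Pd/C, EtOAc) delivers 17.

**Step 3.**
- The risks are thermal loss of the ynoate at 190 °C, sluggish conjugation of 6, and some six-membered 4-hydroxyisochromanone in the acid stage.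
- The fallback sets out from 5 and comes back at 9.
- Compound 5 is heated at lower temperature (toluene, 110 °C) with acyclic 1-methoxy-1,3-bis(trimethylsilyloxy)buta-1,3-diene. Aromatisation then occurs by elimination on mild fluoride work-up rather than by ethylene extrusion.
- This gives methyl 2-[(4R)-2,2-dimethyl-1,3-dioxolan-4-yl]-4,6-dihydroxybenzoate F5.
- Double O-methylation of F5 (MeI, K2CO3, acetone, reflux) gives 9. Compound 9 is isolated and taken to 11 in a separate acid stage (TsOH, wet THF), long enough to equilibrate to the phthalide.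

**Step 1.**
- The risks are over-reduction, loss of the volatile alkyne 3, and slight epimerisation of 2 in basic methanol.
- The fallback sets out from 2 (the same DIBAL-H reduction of 1, worked up cold) and comes back at 5, skipping 3.
- Corey–Fuchs olefination of 2 (CBr4, PPh3, CH2Cl2, 0 °C) gives the non-volatile (R)-4-(2,2-dibromoethenyl)-2,2-dimethyl-1,3-dioxolane F6.
- n-BuLi (2.1 equiv, THF, −78 °C) converts F6 directly into acetylide 4, which is trapped in the same flask with ClCO2Me to give 5.

## Further compounds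
F1 | step 6 | (S)-3-(but-3-en-1-yl)-5,7-dimethoxyisobenzofuran-1(3H)-one | COc1cc(OC)c2c(c1)[C@H](CCC=C)OC2=O
F2 | step 6 | non-8-en-1-ylmagnesium bromide | C=CCCCCCCC[Mg]Br
F3 | step 6 | (S)-dodec-11-en-2-ol | C=CCCCCCCCC[C@H](C)O
F4 | step 6 | (S)-3-[(3E,13S)-13-hydroxytetradec-3-en-1-yl]-5,7-dimethoxyisobenzofuran-1(3H)-one | COc1cc(OC)c2c(c1)[C@H](CC/C=C/CCCCCCCC[C@H](C)O)OC2=O
F5 | step 3 | methyl 2-[(4R)-2,2-dimethyl-1,3-dioxolan-4-yl]-4,6-dihydroxybenzoate | COC(=O)c1c(O)cc(O)cc1[C@H]1OC(C)(C)OC1
F6 | step 1 | (R)-4-(2,2-dibromoethenyl)-2,2-dimethyl-1,3-dioxolane | BrC(Br)=C[C@H]1OC(C)(C)OC1
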